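The 31-membered lactone ring (carbonyl C1, ring oxygen, C2 to C30 all unsubstituted methylenes, no stereocentres) is cut on both sides of C17, at C16–C17 and C17–C18. C17 arrives alone as the doubly acidic carbon of bis(phenylsulfonyl)methane and is alkylated twice by the two primary bromide termini of one open chain, so a single operation forms both C–C bonds and closes the macrocycle. That chain, 13-bromotridecyl 16-bromohexadecanoate, already holds the C1–O–C30 ester link and comes in two steps from a commercial bromo acid and a commercial diol. Reductive loss of both sulfonyl groups then turns C17 back into a methylene.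

Key step: step 3

Remark: the target is triacontan-30-olide, achiral, with 30 ring carbons accounted for as 16 (bromo acid) + 1 (bis-sulfone carbon) + 13 (diol); the dibromo ester needs no protecting group, and its bromides are activated in the flask by catalytic Bu4NI instead of by a separate halide-exchange step.

Step 1
Reactants: 1 tridecane-1,13-diol
Product: 2 13-bromotridecan-1-ol
Conditions: 48% aq. HBr (1.2 equiv), toluene, reflux
Reagents that add atoms: hydrogen bromide, Br
Why: Acid-mediated SN2 displacement of a protonated primary hydroxyl by bromide (known monobromination of α,ω-diols); the bromo alcohol passes into the toluene layer, where aggregation shields its remaining hydroxyl, so the second substitution should lag behind and the minor diol and dibromide are removed by chromatography.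

Step 2
Reactants: 2 13-bromotridecan-1-ol; 3 16-bromohexadecanoic acid
Product: 4 13-bromotridecyl 16-bromohexadecanoate
Conditions: TsOH·H2O (5 mol %), toluene, reflux, Dean–Stark
Reagents that add atoms: none
Why: Fischer esterification driven to completion by azeotropic removal of water, as in wax-ester preparation from a long-chain acid and a long-chain primary alcohol; both primary C–Br bonds are inert to catalytic sulfonic acid in toluene.

Step 3
Reactants: 4 13-bromotridecyl 16-bromohexadecanoate; 5 bis(phenylsulfonyl)methane
Product: 8 17,17-bis(phenylsulfonyl)triacontan-30-olide, via 14,14-bis(phenylsulfonyl)tetradecyl 16-bromohexadecanoate 6 (not isolated), via 13-bromotridecyl 17,17-bis(phenylsulfonyl)heptadecanoate 7 (not isolated)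
Conditions: Cs2CO3 (4 equiv), Bu4NI (10 mol %), dry DMF, 60 °C; 4 + 5 (1:1) in DMF–THF added by syringe pump over 24 h (final ca. 3 mM), then 60 °C, 24 h
Reagents that add atoms: none
Why: Cs2CO3 deprotonates 5 (pKa about 12 in DMSO) and the soft carbanion displaces either primary bromide of 4 by SN2, giving 6 (C17–C18 made first) or 7 (C16–C17 made first) in parallel; renewed deprotonation of the still acidic monoalkylated bis-sulfone and a second SN2 at the remaining chain end should close the ring, so both intermediates converge on 8. The closest known reaction type is macrocyclisation by double alkylation of an active-methylene compound (malonate, TosMIC, bis-sulfone) with an α,ω-dihalide under caesium carbonate at high dilution. The single ring, the 31-membered lactone, is closed in a 31-exo-tet mode at a primary carbon, and no stereocentre is created. Chemoselectivity for C-alkylation at the bis-sulfone carbon rests on the gap of more than fifteen pK units between that carbon and the ester α-methylene C2, and carbonate in dry DMF should leave the ester intact. Ring formation must beat oligomerisation and double capping of one chain; strict 1:1 stoichiometry and slow co-addition into dilute base keep the stationary concentrations below the effective molarity of a strain-free large ring, while Bu4NI as halide-exchange catalyst and the loosely paired caesium carbanion speed up the hindered second alkylation.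

Step 4
Reactants: 8 17,17-bis(phenylsulfonyl)triacontan-30-olide
Product: 10 triacontan-30-olide, via 17-(phenylsulfonyl)triacontan-30-olide 9 (not isolated)
Conditions: 6% Na(Hg) (excess), Na2HPO4, THF–MeOH (2:1), −20 °C to rt
Reagents that add atoms: none
Why: Reductive desulfonylation by electron transfer from sodium amalgam: cleavage of the first C–S bond gives a sulfonyl-stabilised carbanion that is protonated to the racemic monosulfone 9, a second cleavage and protonation leave C17 as CH2, and the Na2HPO4 buffer traps methoxide so that the unstrained macrolactone, whose isolated ester carbonyl is not reduced by amalgam, should survive.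

Compound list
1 | tridecane-1,13-diol | OCCCCCCCCCCCCCO | starting material
2 | 13-bromotridecan-1-ol | OCCCCCCCCCCCCCBr | intermediate
3 | 16-bromohexadecanoic acid | OC(=O)CCCCCCCCCCCCCCCBr | starting material
4 | 13-bromotridecyl 16-bromohexadecanoate | BrCCCCCCCCCCCCCCCC(=O)OCCCCCCCCCCCCCBr | intermediate
5 | bis(phenylsulfonyl)methane | O=S(=O)(CS(=O)(=O)c1ccccc1)c1ccccc1 | starting material
6 | 14,14-bis(phenylsulfonyl)tetradecyl 16-bromohexadecanoate | BrCCCCCCCCCCCCCCCC(=O)OCCCCCCCCCCCCCC(S(=O)(=O)c1ccccc1)S(=O)(=O)c1ccccc1 | intermediate (not isolated)
7 | 13-bromotridecyl 17,17-bis(phenylsulfonyl)heptadecanoate | BrCCCCCCCCCCCCCOC(=O)CCCCCCCCCCCCCCCC(S(=O)(=O)c1ccccc1)S(=O)(=O)c1ccccc1 | intermediate (not isolated)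
8 | 17,17-bis(phenylsulfonyl)triacontan-30-olide | O=C1CCCCCCCCCCCCCCCC(S(=O)(=O)c2ccccc2)(S(=O)(=O)c2ccccc2)CCCCCCCCCCCCCO1 | intermediate
9 | 17-(phenylsulfonyl)triacontan-30-olide, racemic at C17 | O=C1CCCCCCCCCCCCCCCC(S(=O)(=O)c2ccccc2)CCCCCCCCCCCCCO1 | intermediate (not isolated)
10 | triacontan-30-olide (1-oxacyclohentriacontan-2-one), no stereocentres | O=C1CCCCCCCCCCCCCCCCCCCCCCCCCCCCCO1 | target

Total step count: 4
Longest linear sequence: 4 steps (1 → 2 → 4 → 8 → 10)

Steps most likely to fail

Step 3. The intermolecular first alkylation may be slow at the dilution that ring closure needs, and the hindered carbanions of 6 and 7 may alkylate too slowly to outrun chain extension, so that oligomers and doubly capped chains form. The fallback sets out from 2, 3 and 5 and comes back at 8. It keeps the bis-sulfone carbon for chain assembly but closes the ring at the C1–O bond. Excess 5 is monoalkylated with 2 (Cs2CO3, DMF, 50 °C) to 14,14-bis(phenylsulfonyl)tetradecan-1-ol F1. Acid 3 is esterified (MeOH, cat. H2SO4, reflux) to methyl 16-bromohexadecanoate F2. F1 is alkylated with excess F2 at high concentration (Cs2CO3, Bu4NI, DMF, 80 °C), where the sluggish second alkylation can be forced, to methyl 30-hydroxy-17,17-bis(phenylsulfonyl)triacontanoate F3. Saponification (LiOH, THF–H2O) gives 30-hydroxy-17,17-bis(phenylsulfonyl)triacontanoic acid F4. Yamaguchi macrolactonisation (2,4,6-trichlorobenzoyl chloride, Et3N, THF, then slow addition to 4-(dimethylamino)pyridine in toluene at reflux) should give 8, from which step 4 follows.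

Step 4. Methoxide formed at the amalgam surface may open the lactone by methanolysis, or the reduction may stall after loss of the first sulfonyl group. The fallback sets out from 8 and comes back at 10; it accepts ring opening and drives it to completion. Mg turnings in MeOH–THF at 50 °C remove both sulfonyl groups and transesterify the lactone to methyl 30-hydroxytriacontanoate F5 (NaOMe is added at the end if lactone remains). LiOH in THF–H2O gives 30-hydroxytriacontanoic acid F6. Yamaguchi macrolactonisation under high dilution (2,4,6-trichlorobenzoyl chloride, Et3N, THF, then slow addition to 4-(dimethylamino)pyridine in toluene at reflux) should return 10.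

Step 1. The substitution may not stop cleanly after one hydroxyl, leaving a statistical mixture of diol, bromo alcohol and dibromide that is tedious to separate. The fallback sets out from 1 and 3 and comes back at 4, bypassing steps 1 and 2; the diol is desymmetrised by acylation instead of by bromination. Acid 3 is esterified with a fourfold excess of 1 (TsOH·H2O, toluene, Dean–Stark; the surplus diol crystallises on cooling and is recycled) to 13-hydroxytridecyl 16-bromohexadecanoate F7. An Appel reaction (CBr4, PPh3, CH2Cl2, 0 °C) then converts the remaining hydroxyl into the bromide and should give 4.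

Further compounds
F1 | step 3 | 14,14-bis(phenylsulfonyl)tetradecan-1-ol | OCCCCCCCCCCCCCC(S(=O)(=O)c1ccccc1)S(=O)(=O)c1ccccc1
F2 | step 3 | methyl 16-bromohexadecanoate | COC(=O)CCCCCCCCCCCCCCCBr
F3 | step 3 | methyl 30-hydroxy-17,17-bis(phenylsulfonyl)triacontanoate | COC(=O)CCCCCCCCCCCCCCCC(S(=O)(=O)c1ccccc1)(S(=O)(=O)c1ccccc1)CCCCCCCCCCCCCO
F4 | step 3 | 30-hydroxy-17,17-bis(phenylsulfonyl)triacontanoic acid | OC(=O)CCCCCCCCCCCCCCCC(S(=O)(=O)c1ccccc1)(S(=O)(=O)c1ccccc1)CCCCCCCCCCCCCO
F5 | step 4 | methyl 30-hydroxytriacontanoate | COC(=O)CCCCCCCCCCCCCCCCCCCCCCCCCCCCCO
F6 | step 4 | 30-hydroxytriacontanoic acid | OC(=O)CCCCCCCCCCCCCCCCCCCCCCCCCCCCCO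
F7 | step 1 | 13-hydroxytridecyl 16-bromohexadecanoate | BrCCCCCCCCCCCCCCCC(=O)OCCCCCCCCCCCCCO
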